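Readings and results were generated by integration with constants of no real substance, and the scatter is random.

| flask | solid substrate | acid | scavenger | remark | time |
|---|---|---|---|---|---|
| south | 0.025 M | 0.50 mM | 0.80 equiv (fed, over 10 min) | run made earlier |  |
| east | 0.10 M | 0.50 mM | 0.80 equiv (fed, over 10 min) | run made earlier |  |
| flask | 0.050 M | 0.500 mM | 0.800 equiv (fed, over 10 min) |  | 6.0 h |

| run | time / h | solid substrate / % | product / % |
|---|---|---|---|
| south | 0.250 | 93.7 | 2.5 |
| south | 0.417 | 90.0 | 5.2 |
| south | 0.667 | 83.7 | 10.7 |
| south | 1.00 | 76.8 | 15.0 |
| south | 1.50 | 66.9 | 25.2 |
| south | 2.50 | 46.2 | 41.9 |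
| south | 4.00 | 15.8 | 72.4 |
| east | 0.250 | 97.4 | 1.6 |
| east | 0.417 | 97.2 | 1.8 |
| east | 0.667 | 94.6 | 2.2 |
| east | 1.00 | 94.6 | 5.7 |
| east | 1.50 | 91.6 | 5.2 |
| east | 2.50 | 87.5 | 11.6 |
| east | 4.00 | 79.0 | 18.3 |

(standard deviation of a reading: 1 percentage point)

- acid is the free proton; pH is minus the decimal logarithm of its molar concentration
- in percentages every species weighs as the solid substrate in it: one homo dimer counts as two
- for weak acid the idle adduct is counted in
- as a solid, counted per litre of solution: solid substrate
- steps that have been proposed: starting material + acid -> weak acid + acid + product; weak acid <-> conjugate base + acid; starting material -> weak acid + product; starting material + weak acid <-> idle adduct; weak acid + scavenger -> scavenged by-product; 2 starting material -> homo dimer; solid substrate <-> starting material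
- at the start none of the solid substrate is in solution
- what has only dissolved of solid substrate counts as not reacted
- apart from what has only dissolved, what has gone from solid substrate into another species counts as reacted, even if it can come back

- part of the solid substrate that has reacted (what has only dissolved counts as not reacted) at 6.0 h
- pH of the solution at 6.0 h

- At 4.00 h, the last reading of both earlier runs, the south flask has lost solid substrate at an average of 0.00526 M h⁻¹. I call this F, the solid substrate lost per litre per hour.
- The east flask, charged 0.10 M against 0.025 M, gives 0.00525 M h⁻¹, the same reading.
- So the rate does not follow the amount of solid. I take the order in solid as zero, and I leave open how dissolving and the reaction in solution share in setting F.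
- From above: what has reacted cannot exceed what has left the solid. At F this flask's solid lasts 9.50 h, longer than 6.0 h, so I estimate the loss by a straight line, which gives 63.1 %.
- From below: the solid lost but not yet product is 0.00295 M in south and 0.00270 M in east. Taking the larger as wholly unreacted gives 57.2 %.
- That gap also holds idle adduct, which counts as reacted. I cannot split it by hand, so my bracket stops there. For the pH I take the acid charge as it stands.
- The forecast says 56 % and pH 3.3 for a “zero-order, dissolution-fed regime”, just below my bracket.
- The flask gives 59.4 % and pH 3.30.

    starting material + acid → weak acid + acid + product (k = 87.0 L mol⁻¹ min⁻¹)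
    weak acid ⇌ conjugate base + acid, settled at all times (K = 2.00 × 10⁻⁸ M)
    starting material → weak acid + product (k = 0.0208 min⁻¹)
    starting material + weak acid ⇌ idle adduct, settled at all times (K = 510 L mol⁻¹)
    weak acid + scavenger → scavenged by-product (k = 2.84 L mol⁻¹ min⁻¹)
    2 starting material → homo dimer (k = 0.00111 L mol⁻¹ min⁻¹)
    solid substrate ⇌ starting material, rate k7*(cs7 - [starting material]) while solid is left; crystals form when [starting material] > cs7 (solubility = 4.20 mM, k = 0.0290 min⁻¹)

- This flask, whose solid lasts 9.50 h at F, still holds 38.1 % of it at 6.00 h. The neighbour flask, charged 0.020 M with its recipe otherwise held, has at the same F a solid that lasts 3.80 h, shorter than 6.0 h. At 6.00 h that neighbour holds 0 % solid substrate, and 99.6 % of its charge has reacted.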